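# Proposed synthesis of 15-keto-PGF2α by a reductive vinylogous aldol ring closure

## Analysis of the target

15-Keto-PGF2α (27) is a C20 acid built on a single cyclopentane (C8 to C12). The ring carries the seven-carbon acid chain with its 5Z alkene at C8 and the eight-carbon chain at C12, in which a 13E alkene is conjugated to the C15 ketone. Its four stereocentres are contiguous, (8R,9S,11R,12R): the two chains are trans, the hydroxyls at C9 and C11 are cis to each other and to the C8 chain, and the C11 hydroxyl is trans to the C12 chain. Neither chain holds a stereocentre. The C11 hydroxyl is δ to the ketone through the alkene, so the molecule is a vinylogous β-hydroxy ketone that base can dehydrate or cleave by retro-aldol reaction. The enone is also an acceptor for hydrides, ylides and other nucleophiles, the Z alkene excludes hydrogenation and unselective alkene cleavage, and the acid has to be freed without hydroxide at the end. The difficulty is that three of the four ring substituents sit on one face of a flexible ring, and that the usual chain-building reagents of prostaglandin chemistry do not tolerate the C15 ketone. The strategy rests on one feature: through the C13=C14 alkene the C15 ketone makes C12 the γ-carbon of a dienolate (O15, C15, C14, C13, C12), and the carbinol carbon C11 is its ring neighbour. The ring bond C11–C12 is therefore a vinylogous aldol bond, and the enone itself can be the group that closes the ring.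

## Retrosynthetic reasoning

**Deprotection (27 from 26 from 25).** The last two operations only remove a methyl ester and a silyl ether. The methyl ester in 26 is kept until the end because the ring-forming step needs an aprotic, non-acidic substrate. It is removed enzymatically, since hydroxide could reverse or dehydrate the δ-hydroxy enone. The C9 silyl ether of 25 is the only protecting group on the ring and falls to buffered fluoride.

**Ring closure (25 from 23 through 24).** The C11–C12 bond is cut. It is the only ring bond flanked on one side by a carbinol carbon and on the other by a carbon that is vinylogously α to the ketone. Cutting it turns the ketone from a group that must be masked into the activating group. A cut at C8–C12, the usual conjugate-addition logic, would force C15 to the alcohol level and back. The disconnection removes the ring and two stereocentres (C11, C12) and leaves the acyclic aldehyde 23, which has only C8 and C9 to control. The C12 oxygen of 23 is a leaving group, so its configuration does not matter. The forward reaction must generate dienolate 24 without base, because C10 lies between the aldehyde and a β-silyloxy group. It must also bond through C12 rather than C14 and set the 11α,12β arrangement.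

**Unmasking and activation (23 from 22 from 21).** The route needs two aldehydes in succession, first at C12 and then at C11. C11 is therefore carried as a dimethyl acetal from the start and released only in the last step before the ring closure. This avoids any protecting-group exchange or oxidation on the sensitive γ-acetoxy enone. The acetate of 22 comes from carbinol 21 by simple acylation.

**Enone chain (21 from 16 and 20).** The C12–C13 bond is cut between the α-branched aldehyde 16 and the iodoenone 20. This joins the whole C13–C20 unit in its final oxidation state and creates the C12 oxygen at the same time. The forward reaction needs an alkenyl nucleophile that adds to an aldehyde in the presence of two esters and a ketone, which points to a chromium-mediated coupling. Iodide 20 is traced to chloride 19 and further to hexanoyl chloride 17 and acetylene 18.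

**Acid chain and carboxyl differentiation (16 from 15, 14, 13, and 13 from 10 and 11).** The C5=C6 alkene is cut to aldehyde 10 and phosphonium salt 11, which gives the Z geometry. This order also solves the main chemoselectivity problem of the acyclic series, the distinction between the C1 and C12 carboxyl carbons. After the olefination C1 is a free acid and C12 a methyl ester (13). A nucleophilic hydride then reduces only the ester (14), C1 is methylated (15), and the C12 alcohol is oxidised (16). A direct alkylation with the complete chain would have given a diester with no reliable way to reduce only the hindered ester.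

**Stereodiad and backbone (10 from 9 from 8, 8 from 5 and 6, 5 from 4, 4 from 1 and 2).** The C7–C8 bond is cut to the β-hydroxy ester 5 and allyl bromide 6. Alkylation of the dianion 7 sets C8 anti to the C9 oxygen, which is the 8,9-cis relationship of the ring, and the allyl group is a masked C6 aldehyde. C9 comes from asymmetric hydrogenation of keto ester 4. Keto ester 4 is assembled from methyl acetate 1 and the commercial acetal ester 2, which supplies C10 and the masked C11 aldehyde.

## Alternatives that were turned down

**Alternative 1: cyclopropylcarbinyl solvolysis.**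
- Disconnection: the C11–O bond and the C13=C14 alkene of the hydroxy lactone A1 are traced back to a C11–C13 bond and a C14–C15 epoxide, that is, to the cyclopropane-fused lactone epoxide A2.
- Forward key step: acid opens the epoxide at C14, the cyclopropane bond C11–C13 breaks to give the E alkene, and the nucleophile enters at C11 from the face opposite the departing carbon.
- For: one stereospecific event on a rigid framework delivers both the 11α-hydroxyl and the E alkene. The rearrangement type is established, whereas the chosen key step is not, so on precedent this alternative is stronger. Its usual weakness, a C15 epimer mixture, does not matter here because C15 ends as a ketone.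
- Against: A1 still lacks the acid chain. Lactone reduction and ylide olefination both attack a C15 ketone, so C15 must stay a protected alcohol and be oxidised last, at least five operations after the key step. A2, with four ring stereocentres and the epoxide side chain, needs a long linear preparation. The cation can also be captured at C13 or C14, or lose a proton.
- Comparison: the chosen route reaches the target two steps after ring closure and uses the ketone instead of working around it.

**Alternative 2: enzymatic Baeyer–Villiger oxidation.**
- Disconnection: the C9–O bond of the bicyclic lactone A4 is traced back to the cyclobutanone A3, used as the racemate.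
- Forward key step: a monooxygenase inserts oxygen between the carbonyl carbon and C9 of the (1R,5S) enantiomer with retention.
- For: A3 is cheap, the enzyme gives essentially one enantiomer without any chiral reagent, and everything downstream of A4 is well-trodden chemistry. In reliability this alternative is superior.
- Against: only half of the racemate can become A4, since the other enantiomer is diverted to a regioisomeric lactone that has to be separated. A4 contains only C8, C9 and the lactone. The C11 hydroxyl, the C12 stereocentre and both chains remain to be installed. The acid chain again needs the lactol and ylide steps that a C15 ketone does not survive. This amounts to roughly ten further steps.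
- Comparison: the chosen route forms C11 and C12 in the ring-closing step with both chains already in place.

**Alternative 3: enzymatic bis-dioxygenation.**
- Disconnection: all ring bonds and three C–O bonds are traced back to arachidonic acid A5.
- Forward key step: the cyclooxygenase converts A5 into the hydroperoxy endoperoxide A6 in one operation that sets every stereocentre.
- For: reduction of both peroxide groups would give A7, and selective oxidation of its allylic C15 alcohol would give the target. At three operations from a commercial acid this is far shorter than the chosen route and fully stereocontrolled. On step economy it cannot be matched.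
- Against: the enzyme inactivates itself after a limited number of turnovers and has to be isolated from tissue, so the method is confined to small scale. A6 is a labile peroxide that isomerises to keto-alcohols in water within minutes, so its reduction must compete with decomposition. The C15 stereocentre is built only to be destroyed.
- Comparison: the chosen route offers stable intermediates, ordinary reagents, scalability and access to analogues, at the price of length and an untested key step.

Key step: step 15

Remark on the chemistry: atom labels C1 to C20 follow prostaglandin numbering. Compounds 21, 22 and 23 are carried as mixtures of both configurations at C12, because this carbon becomes trigonal in step 15.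

## Route

Step 1
Reactants: 1 methyl acetate; 2 methyl 3,3-dimethoxypropanoate
Product: 4 methyl 5,5-dimethoxy-3-oxopentanoate, via lithium enolate of methyl acetate 3 (not isolated)
Conditions: LiN(i-Pr)2 (2.2 equiv), THF, −78 °C; 1 (2.2 equiv); then 2, −78 → −30 °C; aq. NH4Cl
Reagents that add atoms: none
Why: Crossed Claisen condensation: enolate 3 adds to the ester carbonyl of 2 and methoxide leaves; the excess enolate converts the product into its stable β-keto ester enolate, which drives the reaction, and the low temperature keeps 2 from losing methoxide by β-elimination.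

Step 2
Reactants: 4 methyl 5,5-dimethoxy-3-oxopentanoate
Product: 5 methyl (3S)-3-hydroxy-5,5-dimethoxypentanoate
Conditions: RuCl2[(S)-BINAP] (0.5 mol %), H2 (50 atm), MeOH, 50 °C
Reagents that add atoms: none
Why: Noyori asymmetric hydrogenation of a β-keto ester: the ester carbonyl chelates divalent ruthenium and hydride is delivered to one face of the ketone, (S)-BINAP giving the 3S carbinol (later C9) as in the simple 3-oxobutanoate series. The dimethyl acetal is inert in methanol and no other reducible group is present.

Step 3
Reactants: 5 methyl (3S)-3-hydroxy-5,5-dimethoxypentanoate; 6 allyl bromide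
Product: 8 methyl (2S,3S)-3-hydroxy-5,5-dimethoxy-2-(prop-2-en-1-yl)pentanoate, via dilithium alkoxide enolate 7 (not isolated)
Conditions: LiN(i-Pr)2 (2.2 equiv), THF, −78 → −20 °C; 6, DMPU, −78 → −10 °C; aq. NH4Cl
Reagents that add atoms: none
Why: Fráter–Seebach alkylation: the chelated dilithium alkoxide enolate 7 is alkylated on the face opposite the C3 substituent, which sets C2 (later C8) anti to the C3 oxygen; this anti relationship in the chain is the 8,9-cis relationship of the ring. The alkoxide is a poor leaving group, so β-elimination does not compete.

Step 4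
Reactants: 8 methyl (2S,3S)-3-hydroxy-5,5-dimethoxy-2-(prop-2-en-1-yl)pentanoate
Product: 9 methyl (2S,3S)-3-[(tert-butyldimethylsilyl)oxy]-5,5-dimethoxy-2-(prop-2-en-1-yl)pentanoate
Conditions: TBSCl, imidazole, DMAP (cat.), DMF, 40 °C
Reagents that add atoms: tert-butyldimethylsilyl chloride, C[Si](C)(Cl)C(C)(C)C
Why: Standard silyl ether formation with silyl chloride and imidazole. The chloride is chosen over the silyl triflate because the triflate is Lewis acidic enough to ionise the dimethyl acetal.

Step 5
Reactants: 9 methyl (2S,3S)-3-[(tert-butyldimethylsilyl)oxy]-5,5-dimethoxy-2-(prop-2-en-1-yl)pentanoate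
Product: 10 methyl (2S,3S)-3-[(tert-butyldimethylsilyl)oxy]-5,5-dimethoxy-2-(2-oxoethyl)pentanoate
Conditions: OsO4 (2 mol %), NaIO4 (4 equiv), 2,6-lutidine, dioxane/H2O (3:1), rt
Reagents that add atoms: osmium tetroxide, O=[Os](=O)(=O)=O; sodium periodate, [Na+].[O-]I(=O)(=O)=O
Why: Lemieux–Johnson oxidative cleavage: catalytic dihydroxylation of the only alkene and periodate cleavage of the diol give the C6 aldehyde. 2,6-Lutidine buffers the medium for the acetal and the silyl ether.

Step 6
Reactants: 10 methyl (2S,3S)-3-[(tert-butyldimethylsilyl)oxy]-5,5-dimethoxy-2-(2-oxoethyl)pentanoate; 11 (4-carboxybutyl)triphenylphosphonium bromide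
Product: 13 (5Z,8S)-8-[(1S)-1-[(tert-butyldimethylsilyl)oxy]-3,3-dimethoxypropyl]-9-methoxy-9-oxonon-5-enoic acid, via carboxylate ylide 12 (not isolated)
Conditions: 11 (2.2 equiv), KN(SiMe3)2 (4.3 equiv), THF, 0 °C; then 10, −78 → 0 °C; pH 5 buffer
Reagents that add atoms: none
Why: Wittig olefination with a non-stabilised ylide under lithium-free conditions, which gives the Z alkene (C5=C6) by kinetic control. The ylide reacts far faster with the aldehyde than with the hindered α-branched ester and is not basic enough to deprotonate C8. The product carries C1 as the free acid and C12 as the ester, which differentiates the two carboxyl carbons.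

Step 7
Reactants: 13 (5Z,8S)-8-[(1S)-1-[(tert-butyldimethylsilyl)oxy]-3,3-dimethoxypropyl]-9-methoxy-9-oxonon-5-enoic acid
Product: 14 (5Z,8R,9S)-9-[(tert-butyldimethylsilyl)oxy]-8-(hydroxymethyl)-11,11-dimethoxyundec-5-enoic acid
Conditions: LiBEt3H (3.5 equiv), THF, 0 °C; H2O, then pH 5 buffer
Reagents that add atoms: none
Why: Chemoselective hydride reduction of a half-ester: the first equivalent of LiBEt3H converts the acid into its lithium carboxylate, which is inert, and further hydride reduces the methyl ester to the primary alcohol. The by-product BEt3 has no B–H bond, so the alkene cannot be hydroborated; the silyl ether and the acetal are unaffected.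

Step 8
Reactants: 14 (5Z,8R,9S)-9-[(tert-butyldimethylsilyl)oxy]-8-(hydroxymethyl)-11,11-dimethoxyundec-5-enoic acid
Product: 15 methyl (5Z,8R,9S)-9-[(tert-butyldimethylsilyl)oxy]-8-(hydroxymethyl)-11,11-dimethoxyundec-5-enoate
Conditions: MeI, KHCO3, DMF, rt
Reagents that add atoms: iodomethane, CI
Why: SN2 O-alkylation of the carboxylate. KHCO3 does not deprotonate the primary alcohol, so no methyl ether forms.

Step 9
Reactants: 15 methyl (5Z,8R,9S)-9-[(tert-butyldimethylsilyl)oxy]-8-(hydroxymethyl)-11,11-dimethoxyundec-5-enoate
Product: 16 methyl (5Z,8S,9S)-9-[(tert-butyldimethylsilyl)oxy]-8-formyl-11,11-dimethoxyundec-5-enoate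
Conditions: Dess–Martin periodinane, NaHCO3, CH2Cl2, 0 °C → rt
Reagents that add atoms: none
Why: Dess–Martin oxidation of the primary alcohol under buffered, non-basic conditions, which spares the acetal and should neither epimerise C8 nor eliminate the β-silyloxy group. The aldehyde is used without chromatography.

Step 10
Reactants: 17 hexanoyl chloride; 18 acetylene
Product: 19 (1E)-1-chlorooct-1-en-3-one
Conditions: AlCl3 (1.1 equiv), CH2Cl2, 0 °C, acetylene stream
Reagents that add atoms: none
Why: Friedel–Crafts-type acylation of acetylene: the acylium ion adds to the alkyne and chloride is captured, giving the β-chlorovinyl ketone, which equilibrates to the E isomer under the Lewis acid.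

Step 11
Reactants: 19 (1E)-1-chlorooct-1-en-3-one
Product: 20 (1E)-1-iodooct-1-en-3-one
Conditions: NaI, acetone, rt, dark
Reagents that add atoms: sodium iodide, [Na+].[I-]
Why: Halide exchange by conjugate addition–elimination (vinylogous acyl substitution) with retention of the E geometry, driven by precipitation of NaCl from acetone.

Step 12
Reactants: 16 methyl (5Z,8S,9S)-9-[(tert-butyldimethylsilyl)oxy]-8-formyl-11,11-dimethoxyundec-5-enoate; 20 (1E)-1-iodooct-1-en-3-one
Product: 21 methyl (5Z,8R,10E)-8-[(1S)-1-[(tert-butyldimethylsilyl)oxy]-3,3-dimethoxypropyl]-9-hydroxy-12-oxoheptadeca-5,10-dienoate (both carbinol epimers)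
Conditions: CrCl2 (4 equiv), NiCl2 (1 mol %), 20 (2 equiv), degassed DMF, rt
Reagents that add atoms: none
Why: Nozaki–Hiyama–Kishi coupling: zerovalent nickel (formed from NiCl2 and CrCl2) inserts into the C–I bond, the alkenyl group passes to trivalent chromium and adds to the aldehyde only, leaving both esters, the ketone and the acetal untouched; the E geometry is retained. The configuration of the new carbinol (C12) is irrelevant, since this carbon becomes trigonal in step 15.

Step 13
Reactants: 21 methyl (5Z,8R,10E)-8-[(1S)-1-[(tert-butyldimethylsilyl)oxy]-3,3-dimethoxypropyl]-9-hydroxy-12-oxoheptadeca-5,10-dienoate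
Product: 22 methyl (5Z,8R,10E)-9-acetoxy-8-[(1S)-1-[(tert-butyldimethylsilyl)oxy]-3,3-dimethoxypropyl]-12-oxoheptadeca-5,10-dienoate (both C12 epimers)
Conditions: Ac2O, pyridine, DMAP (cat.), CH2Cl2, 0 °C
Reagents that add atoms: acetic anhydride, CC(=O)OC(C)=O
Why: DMAP-catalysed acylation of the secondary allylic alcohol. This turns the C12 oxygen into the leaving group of the key step.

Step 14
Reactants: 22 methyl (5Z,8R,10E)-9-acetoxy-8-[(1S)-1-[(tert-butyldimethylsilyl)oxy]-3,3-dimethoxypropyl]-12-oxoheptadeca-5,10-dienoate
Product: 23 methyl (5Z,8R,10E)-9-acetoxy-8-[(1S)-1-[(tert-butyldimethylsilyl)oxy]-3-oxopropyl]-12-oxoheptadeca-5,10-dienoate (both C12 epimers)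
Conditions: Amberlyst-15, acetone/H2O (20:1), rt
Reagents that add atoms: water, O
Why: Acid-catalysed hydrolysis (transacetalisation) of the dimethyl acetal, the most acid-labile group present. The secondary silyl ether, the esters and the acetate, whose ionisation is disfavoured by the electron-poor enone, should persist under these mild conditions. The β-silyloxy aldehyde is used at once.

Step 15
Reactants: 23 methyl (5Z,8R,10E)-9-acetoxy-8-[(1S)-1-[(tert-butyldimethylsilyl)oxy]-3-oxopropyl]-12-oxoheptadeca-5,10-dienoate
Product: 25 methyl (5Z)-7-[(1R,2R,3R,5S)-5-[(tert-butyldimethylsilyl)oxy]-3-hydroxy-2-[(1E)-3-oxooct-1-en-1-yl]cyclopentyl]hept-5-enoate, via samarium dienolate 24 (not isolated)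
Conditions: SmI2 (2.2 equiv, 0.1 M in THF), −78 °C, 23 added slowly; −78 → −40 °C; pH 7 phosphate buffer
Reagents that add atoms: none
Why: Proposed new method: SmI2 transfers one electron to the enone of 23, the radical anion expels the γ-acetate and a second electron gives the trivalent samarium dienolate 24 (O15, C15, C14, C13, C12) without any base, so C10 is never deprotonated and the β-silyloxy aldehyde survives. The γ-carbon C12 then adds to the tethered C11 aldehyde in a 5-(enolexo)-exo-trig closure that forms the C11–C12 bond and the cyclopentane and restores the conjugated E enone. The closest known reaction types are the SmI2 reduction of γ-acyloxy enoates to dienolates that are trapped by protons or carbonyl compounds, the SmI2-mediated intramolecular aldol (Reformatsky-type) cyclisation of α-heterosubstituted ketones, and base-mediated intramolecular vinylogous aldol reactions; the reductive vinylogous closure from a γ-acetoxy enone has not been shown. The step needs γ- over α-attack, and the tether secures it, because bonding through C14 would place an E alkene inside a seven-membered ring when the dienolate has the extended C12=C13 geometry. C12 is controlled by the C8 stereocentre: with the C8–H bond eclipsing C12=C13 (least allylic strain) the aldehyde arm reaches the dienolate face that puts the C13 chain trans to the C7 chain. C11 is controlled by the samarium-bound aldehyde oxygen pointing away from the C13 alkenyl group in an open transition state, which gives the 11,12-trans and therefore 9,11-cis arrangement, possibly assisted by a samarium bridge to O9; this is the untested element. Both C12 epimers of 23 converge on the same dienolate, so that centre needed no control earlier. Chemoselectivity for the enone over the aldehyde rests on the much faster electron transfer to an acyloxy enone at −78 °C in the absence of HMPA.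

Step 16
Reactants: 25 methyl (5Z)-7-[(1R,2R,3R,5S)-5-[(tert-butyldimethylsilyl)oxy]-3-hydroxy-2-[(1E)-3-oxooct-1-en-1-yl]cyclopentyl]hept-5-enoate
Product: 26 methyl (5Z)-7-[(1R,2R,3R,5S)-3,5-dihydroxy-2-[(1E)-3-oxooct-1-en-1-yl]cyclopentyl]hept-5-enoate
Conditions: HF·pyridine, pyridine, THF, 0 °C → rt
Reagents that add atoms: none
Why: Fluoride-induced cleavage of the silyl ether (Si–F bond formation) in a buffered, weakly acidic medium. No base is present that could trigger vinylogous retro-aldol cleavage or dehydration of the δ-hydroxy enone.

Step 17
Reactants: 26 methyl (5Z)-7-[(1R,2R,3R,5S)-3,5-dihydroxy-2-[(1E)-3-oxooct-1-en-1-yl]cyclopentyl]hept-5-enoate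
Product: 27 (5Z)-7-[(1R,2R,3R,5S)-3,5-dihydroxy-2-[(1E)-3-oxooct-1-en-1-yl]cyclopentyl]hept-5-enoic acid (15-keto-PGF2α)
Conditions: pig liver esterase, phosphate buffer pH 7.4/acetone (9:1), 30 °C
Reagents that add atoms: water, O
Why: Enzymatic ester hydrolysis at neutral pH (serine hydrolase, acyl-enzyme mechanism), which frees the acid without exposing the δ-hydroxy enone to hydroxide.

## Compound list

1 | methyl acetate | COC(C)=O | starting material
2 | methyl 3,3-dimethoxypropanoate | COC(=O)CC(OC)OC | starting material
3 | lithium enolate of methyl acetate (lithium 1-methoxyethen-1-olate) | [Li+].[O-]C(=C)OC | intermediate (not isolated)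
4 | methyl 5,5-dimethoxy-3-oxopentanoate | COC(=O)CC(=O)CC(OC)OC | intermediate
5 | methyl (3S)-3-hydroxy-5,5-dimethoxypentanoate | COC(=O)C[C@@H](O)CC(OC)OC | intermediate
6 | allyl bromide (3-bromoprop-1-ene) | C=CCBr | starting material
7 | dilithium alkoxide enolate of 5 | [Li+].[Li+].COC([O-])=C[C@@H]([O-])CC(OC)OC | intermediate (not isolated)
8 | methyl (2S,3S)-3-hydroxy-5,5-dimethoxy-2-(prop-2-en-1-yl)pentanoate | COC(=O)[C@@H](CC=C)[C@@H](O)CC(OC)OC | intermediate
9 | methyl (2S,3S)-3-[(tert-butyldimethylsilyl)oxy]-5,5-dimethoxy-2-(prop-2-en-1-yl)pentanoate | COC(=O)[C@@H](CC=C)[C@@H](O[Si](C)(C)C(C)(C)C)CC(OC)OC | intermediate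
10 | methyl (2S,3S)-3-[(tert-butyldimethylsilyl)oxy]-5,5-dimethoxy-2-(2-oxoethyl)pentanoate | COC(=O)[C@@H](CC=O)[C@@H](O[Si](C)(C)C(C)(C)C)CC(OC)OC | intermediate
11 | (4-carboxybutyl)triphenylphosphonium bromide | OC(=O)CCCC[P+](c1ccccc1)(c1ccccc1)c1ccccc1.[Br-] | starting material
12 | potassium 5-(triphenyl-λ5-phosphanylidene)pentanoate (carboxylate ylide) | [K+].[O-]C(=O)CCCC=P(c1ccccc1)(c1ccccc1)c1ccccc1 | intermediate (not isolated)
13 | (5Z,8S)-8-[(1S)-1-[(tert-butyldimethylsilyl)oxy]-3,3-dimethoxypropyl]-9-methoxy-9-oxonon-5-enoic acid | OC(=O)CCC/C=C\C[C@H](C(=O)OC)[C@@H](O[Si](C)(C)C(C)(C)C)CC(OC)OC | intermediate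
14 | (5Z,8R,9S)-9-[(tert-butyldimethylsilyl)oxy]-8-(hydroxymethyl)-11,11-dimethoxyundec-5-enoic acid | OC(=O)CCC/C=C\C[C@H](CO)[C@@H](O[Si](C)(C)C(C)(C)C)CC(OC)OC | intermediate
15 | methyl (5Z,8R,9S)-9-[(tert-butyldimethylsilyl)oxy]-8-(hydroxymethyl)-11,11-dimethoxyundec-5-enoate | COC(=O)CCC/C=C\C[C@H](CO)[C@@H](O[Si](C)(C)C(C)(C)C)CC(OC)OC | intermediate
16 | methyl (5Z,8S,9S)-9-[(tert-butyldimethylsilyl)oxy]-8-formyl-11,11-dimethoxyundec-5-enoate | COC(=O)CCC/C=C\C[C@H](C=O)[C@@H](O[Si](C)(C)C(C)(C)C)CC(OC)OC | intermediate
17 | hexanoyl chloride | CCCCCC(Cl)=O | starting material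
18 | acetylene (ethyne) | C#C | starting material
19 | (1E)-1-chlorooct-1-en-3-one | CCCCCC(=O)/C=C/Cl | intermediate
20 | (1E)-1-iodooct-1-en-3-one | CCCCCC(=O)/C=C/I | intermediate
21 | methyl (5Z,8R,10E)-8-[(1S)-1-[(tert-butyldimethylsilyl)oxy]-3,3-dimethoxypropyl]-9-hydroxy-12-oxoheptadeca-5,10-dienoate (both epimers at the carbinol carbon, prostaglandin C12) | CCCCCC(=O)/C=C/C(O)[C@@H](C/C=C\CCCC(=O)OC)[C@@H](O[Si](C)(C)C(C)(C)C)CC(OC)OC | intermediate
22 | methyl (5Z,8R,10E)-9-acetoxy-8-[(1S)-1-[(tert-butyldimethylsilyl)oxy]-3,3-dimethoxypropyl]-12-oxoheptadeca-5,10-dienoate (both epimers at prostaglandin C12) | CCCCCC(=O)/C=C/C(OC(C)=O)[C@@H](C/C=C\CCCC(=O)OC)[C@@H](O[Si](C)(C)C(C)(C)C)CC(OC)OC | intermediate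
23 | methyl (5Z,8R,10E)-9-acetoxy-8-[(1S)-1-[(tert-butyldimethylsilyl)oxy]-3-oxopropyl]-12-oxoheptadeca-5,10-dienoate (both epimers at prostaglandin C12; precursor of the key step) | CCCCCC(=O)/C=C/C(OC(C)=O)[C@@H](C/C=C\CCCC(=O)OC)[C@@H](O[Si](C)(C)C(C)(C)C)CC=O | intermediate
24 | trivalent samarium dienolate formed from 23 by loss of acetate (diiodosamarium enolate over O15, C15, C14, C13, C12) | CCCCCC(O[Sm](I)I)=C/C=C/[C@@H](C/C=C\CCCC(=O)OC)[C@@H](O[Si](C)(C)C(C)(C)C)CC=O | intermediate (not isolated)
25 | methyl (5Z)-7-[(1R,2R,3R,5S)-5-[(tert-butyldimethylsilyl)oxy]-3-hydroxy-2-[(1E)-3-oxooct-1-en-1-yl]cyclopentyl]hept-5-enoate | CCCCCC(=O)/C=C/[C@@H]1[C@@H](C/C=C\CCCC(=O)OC)[C@@H](O[Si](C)(C)C(C)(C)C)C[C@H]1O | intermediate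
26 | methyl (5Z)-7-[(1R,2R,3R,5S)-3,5-dihydroxy-2-[(1E)-3-oxooct-1-en-1-yl]cyclopentyl]hept-5-enoate | CCCCCC(=O)/C=C/[C@@H]1[C@@H](C/C=C\CCCC(=O)OC)[C@@H](O)C[C@H]1O | intermediate
27 | (5Z)-7-[(1R,2R,3R,5S)-3,5-dihydroxy-2-[(1E)-3-oxooct-1-en-1-yl]cyclopentyl]hept-5-enoic acid (15-keto-PGF2α) | CCCCCC(=O)/C=C/[C@@H]1[C@@H](C/C=C\CCCC(=O)O)[C@@H](O)C[C@H]1O | target

## Step count and risk assessment

Total step count: 17. Longest linear sequence: 15 (steps 1 to 9 and 12 to 17); steps 10 and 11 form the two-step side branch to iodide 20.

**Step 15 (key step, proposed new method).**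
- What may go wrong: protonation of the dienolate before it cyclises, which would amount to reductive removal of the acetate; competing one-electron reduction of the aldehyde; poor facial selectivity at the aldehyde, which would scramble C11. The last is the most likely, because the open transition state has no rigid element that fixes the aldehyde oxygen.
- Fallback: it uses known reaction types, sets out from aldehyde 16 and returns at 25. Vinylmagnesium bromide at −78 °C adds to the aldehyde of 16 and gives methyl (5Z,8R,9S)-9-[(tert-butyldimethylsilyl)oxy]-8-(1-hydroxyprop-2-en-1-yl)-11,11-dimethoxyundec-5-enoate F1. Acetylation gives the allylic acetate F2, and the acetal is hydrolysed as in step 14 to the aldehyde F3. Pd(PPh3)4 with InI then converts the allylic acetate into an allylindium species by way of the π-allyl complex of palladium. This species adds through its γ-carbon (C12) to the C11 aldehyde, a known intramolecular carbonyl allylation by polarity inversion, and gives the vinylcyclopentanol methyl (5Z)-7-[(1R,2R,3R,5S)-5-[(tert-butyldimethylsilyl)oxy]-2-ethenyl-3-hydroxycyclopentyl]hept-5-enoate F4. Cross-metathesis of F4 with commercial oct-1-en-3-one and the second-generation Hoveyda–Grubbs catalyst installs the E enone and gives 25. The C11 configuration is an open point in this fallback as well, and the cis alkene of the acid chain must stay out of the metathesis.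

**Step 12.**
- What may go wrong: reductive dimerisation or protonation of the activated iodoenone before it couples, and epimerisation at C8 or loss of the β-silyloxy group from the α-branched aldehyde in contact with Lewis acidic chromium salts.
- Fallback: it sets out from 16 and returns at 22. Commercial oct-1-yn-3-ol is silylated to triethyl(oct-1-yn-3-yloxy)silane F5. Hydrozirconation of F5 with Cp2Zr(H)Cl, transfer of the alkenyl group to zinc with Me2Zn and addition to 16 give the allylic alcohol methyl (5Z,8R,10E)-8-[(1S)-1-[(tert-butyldimethylsilyl)oxy]-3,3-dimethoxypropyl]-9-hydroxy-12-[(triethylsilyl)oxy]heptadeca-5,10-dienoate F6. Acetylation gives the acetate F7. Buffered HF·pyridine at 0 °C removes only the more labile triethylsilyl ether and gives the C15 alcohol F8. Oxidation of this allylic alcohol with MnO2 gives 22.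

**Step 7.**
- What may go wrong: slow reduction of the hindered ester next to the silyloxy-bearing carbon, or loss of chemoselectivity if the acid is not fully converted into its carboxylate first.
- Fallback: it sets out from 9 and returns at 14, and removes the ester before the chain is built. Reduction of 9 with i-Bu2AlH gives the alcohol (2R,3S)-3-[(tert-butyldimethylsilyl)oxy]-5,5-dimethoxy-2-(prop-2-en-1-yl)pentan-1-ol F9. Lemieux–Johnson cleavage gives the lactol (4R)-4-[(1S)-1-[(tert-butyldimethylsilyl)oxy]-3,3-dimethoxypropyl]oxolan-2-ol F10. Olefination of F10 with an excess of ylide 12 gives 14 directly. This order is not the first choice because the potassium alkoxide formed in the olefination may induce migration of the silyl group from O9 to the primary oxygen.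

**Step 1.**
- What may go wrong: deprotonation of 2 at C2 followed by β-elimination of methoxide, in competition with addition to the ester carbonyl, and self-condensation of enolate 3.
- Fallback: it sets out from 2 and returns at 4. Saponification with LiOH gives 3,3-dimethoxypropanoic acid F11. F11 is activated with carbonyldiimidazole and condensed with the magnesium enolate of potassium methyl malonate (MgCl2, Et3N); decarboxylation then gives 4 under nearly neutral conditions.

## Further compounds

F1 | step 15 | methyl (5Z,8R,9S)-9-[(tert-butyldimethylsilyl)oxy]-8-(1-hydroxyprop-2-en-1-yl)-11,11-dimethoxyundec-5-enoate (both carbinol epimers) | COC(=O)CCC/C=C\C[C@H](C(O)C=C)[C@@H](O[Si](C)(C)C(C)(C)C)CC(OC)OC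
F2 | step 15 | methyl (5Z,8R,9S)-8-(1-acetoxyprop-2-en-1-yl)-9-[(tert-butyldimethylsilyl)oxy]-11,11-dimethoxyundec-5-enoate (both epimers) | COC(=O)CCC/C=C\C[C@H](C(OC(C)=O)C=C)[C@@H](O[Si](C)(C)C(C)(C)C)CC(OC)OC
F3 | step 15 | methyl (5Z,8R,9S)-8-(1-acetoxyprop-2-en-1-yl)-9-[(tert-butyldimethylsilyl)oxy]-11-oxoundec-5-enoate (both epimers) | COC(=O)CCC/C=C\C[C@H](C(OC(C)=O)C=C)[C@@H](O[Si](C)(C)C(C)(C)C)CC=O
F4 | step 15 | methyl (5Z)-7-[(1R,2R,3R,5S)-5-[(tert-butyldimethylsilyl)oxy]-2-ethenyl-3-hydroxycyclopentyl]hept-5-enoate | C=C[C@@H]1[C@@H](C/C=C\CCCC(=O)OC)[C@@H](O[Si](C)(C)C(C)(C)C)C[C@H]1O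
F5 | step 12 | triethyl(oct-1-yn-3-yloxy)silane (racemic) | CCCCCC(O[Si](CC)(CC)CC)C#C
F6 | step 12 | methyl (5Z,8R,10E)-8-[(1S)-1-[(tert-butyldimethylsilyl)oxy]-3,3-dimethoxypropyl]-9-hydroxy-12-[(triethylsilyl)oxy]heptadeca-5,10-dienoate (isomers at prostaglandin C12 and C15) | CCCCCC(O[Si](CC)(CC)CC)/C=C/C(O)[C@@H](C/C=C\CCCC(=O)OC)[C@@H](O[Si](C)(C)C(C)(C)C)CC(OC)OC
F7 | step 12 | methyl (5Z,8R,10E)-9-acetoxy-8-[(1S)-1-[(tert-butyldimethylsilyl)oxy]-3,3-dimethoxypropyl]-12-[(triethylsilyl)oxy]heptadeca-5,10-dienoate (isomers at prostaglandin C12 and C15) | CCCCCC(O[Si](CC)(CC)CC)/C=C/C(OC(C)=O)[C@@H](C/C=C\CCCC(=O)OC)[C@@H](O[Si](C)(C)C(C)(C)C)CC(OC)OC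
F8 | step 12 | methyl (5Z,8R,10E)-9-acetoxy-8-[(1S)-1-[(tert-butyldimethylsilyl)oxy]-3,3-dimethoxypropyl]-12-hydroxyheptadeca-5,10-dienoate (isomers at prostaglandin C12 and C15) | CCCCCC(O)/C=C/C(OC(C)=O)[C@@H](C/C=C\CCCC(=O)OC)[C@@H](O[Si](C)(C)C(C)(C)C)CC(OC)OC
F9 | step 7 | (2R,3S)-3-[(tert-butyldimethylsilyl)oxy]-5,5-dimethoxy-2-(prop-2-en-1-yl)pentan-1-ol | OC[C@@H](CC=C)[C@@H](O[Si](C)(C)C(C)(C)C)CC(OC)OC
F10 | step 7 | (4R)-4-[(1S)-1-[(tert-butyldimethylsilyl)oxy]-3,3-dimethoxypropyl]oxolan-2-ol (both anomers) | OC1C[C@H](CO1)[C@@H](O[Si](C)(C)C(C)(C)C)CC(OC)OC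
F11 | step 1 | 3,3-dimethoxypropanoic acid | COC(CC(=O)O)OC
A1 | alternative 1 | (3aR,4R,5R,6aS)-5-hydroxy-4-[(1E)-3-hydroxyoct-1-en-1-yl]hexahydro-2H-cyclopenta[b]furan-2-one (C15 epimers) | CCCCCC(O)/C=C/[C@@H]1[C@@H](CC(=O)O2)[C@@H]2C[C@H]1O
A2 | alternative 1 | γ-lactone in which C11, C12 and C13 form a cyclopropane on the β face and C14–C15 is an epoxide (exo oxiranyl group, epoxide isomers) | CCCCCC1OC1[C@H]2[C@@H]3[C@@H](CC(=O)O4)[C@@H]4C[C@H]23
A3 | alternative 2 | (1R,5S)-bicyclo[3.2.0]hept-2-en-6-one (the reacting enantiomer of the racemic ketone) | C1=C[C@@H](CC2=O)[C@@H]2C1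
A4 | alternative 2 | (1S,5R)-2-oxabicyclo[3.3.0]oct-6-en-3-one | C1=C[C@@H](CC(=O)O2)[C@@H]2C1
A5 | alternative 3 | arachidonic acid ((5Z,8Z,11Z,14Z)-icosa-5,8,11,14-tetraenoic acid) | CCCCC/C=C\C/C=C\C/C=C\C/C=C\CCCC(=O)O
A6 | alternative 3 | prostaglandin G2 (15-hydroperoxy 9,11-endoperoxide) | CCCCC[C@H](OO)/C=C/[C@@H]1[C@@H](C/C=C\CCCC(=O)O)[C@@H](OO2)C[C@H]12
A7 | alternative 3 | prostaglandin F2α | CCCCC[C@H](O)/C=C/[C@@H]1[C@@H](C/C=C\CCCC(=O)O)[C@@H](O)C[C@H]1O
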